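The route rests on disconnecting the C2–C1′ bond that links the pyranone ring (ring C of the chromanone) to the phenolic ring B. A rhodium-catalysed asymmetric 1,4-addition of the aryl boronate of the complete exo Diels–Alder cyclohexene to a 3,7-bis(silyloxy)chromone forms this bond, sets C2 under ligand control and sets C3 cis by ketonisation anti to the new aryl group. It exploits the C2=C3–C4=O vinylogous ester of the pyranone as a latent, non-racemisable β-keto aldehyde. The boronate arises from a chiral-borate-promoted Diels–Alder reaction of a 2′-hydroxychalcone with a bromoaryl methylbutadiene; global desilylation ends the synthesis.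

Key step: step 14

Remark: the ligand antipode named in step 9 is that expected from the usual induction model of this catalyst family; if a test reaction shows the opposite sense, the mirror-image ligand (commercial) is used. In step 14 the ligand antipode that furnishes 19 in a test reaction is the one used (both are commercial).

Step 1
Reactants: 1 2,4-dihydroxyacetophenone
Product: 2 1-[2-hydroxy-4-(methoxymethoxy)phenyl]ethanone
Conditions: MOMCl (1.1 equiv), K2CO3, acetone, 0 °C to rt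
Reagents that add atoms: chloromethyl methyl ether (MOMCl), COCCl
Why: Williamson-type O-alkylation in which the 4-hydroxyl reacts selectively because the 2-hydroxyl is deactivated by its hydrogen bond to the ketone; no stereocenter is formed.

Step 2
Reactants: 3 2,4-dihydroxybenzaldehyde
Product: 4 2,4-bis(methoxymethoxy)benzaldehyde
Conditions: MOMCl (2.5 equiv), iPr2NEt, CH2Cl2, 0 °C to rt
Reagents that add atoms: chloromethyl methyl ether (MOMCl), COCCl
Why: Exhaustive methoxymethyl ether formation protects both phenols against the strongly basic condensation that follows.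

Step 3
Reactants: 2 1-[2-hydroxy-4-(methoxymethoxy)phenyl]ethanone; 4 2,4-bis(methoxymethoxy)benzaldehyde
Product: 5 (E)-3-[2,4-bis(methoxymethoxy)phenyl]-1-[2-hydroxy-4-(methoxymethoxy)phenyl]prop-2-en-1-one
Conditions: KOH (50% aq.), EtOH, rt
Reagents that add atoms: none
Why: Claisen–Schmidt aldol condensation of the methyl ketone enolate with the non-enolisable aldehyde followed by E1cB dehydration should give the conjugated E-enone as the thermodynamic isomer.

Step 4
Reactants: 5 (E)-3-[2,4-bis(methoxymethoxy)phenyl]-1-[2-hydroxy-4-(methoxymethoxy)phenyl]prop-2-en-1-one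
Product: 6 (E)-1,3-bis(2,4-dihydroxyphenyl)prop-2-en-1-one
Conditions: HCl (3 M aq.), MeOH, 50 °C, short reaction time
Reagents that add atoms: none
Why: Acid-catalysed acetal exchange with methanol cleaves the three aryl MOM ethers while the 2′-hydroxychalcone should survive brief exposure.

Step 5
Reactants: 6 (E)-1,3-bis(2,4-dihydroxyphenyl)prop-2-en-1-one
Product: 7 (E)-3-[2,4-bis(tert-butyldimethylsilyloxy)phenyl]-1-[4-(tert-butyldimethylsilyloxy)-2-hydroxyphenyl]prop-2-en-1-one
Conditions: TBSCl (3.2 equiv), imidazole, DMF, 0 °C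
Reagents that add atoms: tert-butyldimethylsilyl chloride (TBSCl), CC(C)(C)[Si](C)(C)Cl
Why: Selective silylation in which the three free phenols react and the carbonyl-chelated 2′-hydroxyl is left untouched; this hydroxyl is needed later for boron chelation.

Step 6
Reactants: 8 3-bromo-4-hydroxybenzaldehyde
Product: 9 3-bromo-4-(tert-butyldimethylsilyloxy)benzaldehyde
Conditions: TBSCl, imidazole, DMF, rt
Reagents that add atoms: tert-butyldimethylsilyl chloride (TBSCl), CC(C)(C)[Si](C)(C)Cl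
Why: Standard silyl ether formation protects the phenol that sits ortho to the bromine handle.

Step 7
Reactants: 9 3-bromo-4-(tert-butyldimethylsilyloxy)benzaldehyde
Product: 10 (E)-4-[3-bromo-4-(tert-butyldimethylsilyloxy)phenyl]but-3-en-2-one
Conditions: Ph3P=CHC(O)CH3, toluene, 90 °C
Reagents that add atoms: 1-(triphenylphosphoranylidene)propan-2-one, CC(=O)C=P(c1ccccc1)(c1ccccc1)c1ccccc1
Why: Wittig olefination with a stabilised acyl ylide should give the E-enone selectively.

Step 8
Reactants: 10 (E)-4-[3-bromo-4-(tert-butyldimethylsilyloxy)phenyl]but-3-en-2-one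
Product: 11 (E)-1-[3-bromo-4-(tert-butyldimethylsilyloxy)phenyl]-3-methylbuta-1,3-diene
Conditions: Ph3PCH3Br, NaHMDS, THF, 0 °C; then 10, 0 °C to rt
Reagents that add atoms: methyltriphenylphosphonium bromide, C[P+](c1ccccc1)(c1ccccc1)c1ccccc1.[Br-]
Why: Wittig methylenation of the ketone carbonyl by the non-stabilised ylide converts the enone into the 1-aryl-3-methylbuta-1,3-diene without touching the E-styrenyl double bond.

Step 9
Reactants: 7 (E)-3-[2,4-bis(tert-butyldimethylsilyloxy)phenyl]-1-[4-(tert-butyldimethylsilyloxy)-2-hydroxyphenyl]prop-2-en-1-one; 11 (E)-1-[3-bromo-4-(tert-butyldimethylsilyloxy)phenyl]-3-methylbuta-1,3-diene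
Product: 12 [(1R,2R,6S)-2-[3-bromo-4-(TBSO)phenyl]-6-[2,4-bis(TBSO)phenyl]-4-methylcyclohex-3-en-1-yl][2-hydroxy-4-(TBSO)phenyl]methanone (all-trans exo adduct; TBSO = tert-butyldimethylsilyloxy)
Conditions: (S)-VANOL (3,3′-diphenyl-2,2′-bi-1-naphthol), BH3·THF, AcOH, THF, rt; evaporate; 7 + 11 (excess), PhCF3, rt; aq. NaHCO3 work-up
Reagents that add atoms: none
Why: Chiral-borate-promoted asymmetric Diels–Alder reaction in which chelation of boron between the 2′-hydroxyl and carbonyl oxygens of 7 activates the enone, the 1-aryl-3-methyl diene adds with ortho/para regiochemistry, the E geometry of the chalcone fixes the trans relation of aroyl and aryl groups, exo approach places the bromoaryl group trans to the aroyl group, and the ligand shields one enone face so that the (1R,2R,6S) enantiomer should result; the endo isomer expected as a by-product is removed by chromatography.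

Step 10
Reactants: 12 [(1R,2R,6S)-2-[3-bromo-4-(TBSO)phenyl]-6-[2,4-bis(TBSO)phenyl]-4-methylcyclohex-3-en-1-yl][2-hydroxy-4-(TBSO)phenyl]methanone
Product: 13 [(1R,2R,6S)-2-[3-(5,5-dimethyl-1,3,2-dioxaborinan-2-yl)-4-(TBSO)phenyl]-6-[2,4-bis(TBSO)phenyl]-4-methylcyclohex-3-en-1-yl][2-hydroxy-4-(TBSO)phenyl]methanone
Conditions: bis(neopentyl glycolato)diboron, PdCl2(dppf) (5 mol %), KOAc, 1,4-dioxane, 85 °C
Reagents that add atoms: bis(neopentyl glycolato)diboron, CC1(C)COB(OC1)B1OCC(C)(C)CO1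
Why: Miyaura borylation, in which oxidative addition of zerovalent palladium into the C–Br bond, acetate-assisted transmetalation from the diboron reagent and reductive elimination install the boronate without affecting the ketone, the free phenol or the stereocenters.

Step 11
Reactants: 14 7-hydroxy-4H-chromen-4-one
Product: 15 7-(tert-butyldimethylsilyloxy)-4H-chromen-4-one
Conditions: TBSCl, imidazole, DMF, rt
Reagents that add atoms: tert-butyldimethylsilyl chloride (TBSCl), CC(C)(C)[Si](C)(C)Cl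
Why: Standard silylation protects the phenol before the oxidation of the pyranone double bond.

Step 12
Reactants: 15 7-(tert-butyldimethylsilyloxy)-4H-chromen-4-one
Product: 17 3-hydroxy-7-(tert-butyldimethylsilyloxy)-4H-chromen-4-one, via 2,3-epoxychroman-4-one 16 (not isolated)
Conditions: DMDO, acetone/CH2Cl2, 0 °C to rt; then p-TsOH·H2O (cat.), CH2Cl2, rt
Reagents that add atoms: dimethyldioxirane (DMDO), CC1(C)OO1
Why: Electrophilic epoxidation of the enol-ether C2=C3 bond by the dioxirane, followed by acid-catalysed epoxide opening at the acetal carbon C2 and loss of the C3 proton (epoxide-to-enol isomerisation), should deliver the 3-hydroxychromone, in which no stereocenter remains.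

Step 13
Reactants: 17 3-hydroxy-7-(tert-butyldimethylsilyloxy)-4H-chromen-4-one
Product: 18 3,7-bis(tert-butyldimethylsilyloxy)-4H-chromen-4-one
Conditions: TBSCl, imidazole, DMF, rt
Reagents that add atoms: tert-butyldimethylsilyl chloride (TBSCl), CC(C)(C)[Si](C)(C)Cl
Why: Silylation of the acidic enolic 3-hydroxyl masks the metal-chelating 3-hydroxy-4-pyranone motif and gives the 1,4-acceptor for the coupling.

Step 14
Reactants: 13 [(1R,2R,6S)-2-[3-(5,5-dimethyl-1,3,2-dioxaborinan-2-yl)-4-(TBSO)phenyl]-6-[2,4-bis(TBSO)phenyl]-4-methylcyclohex-3-en-1-yl][2-hydroxy-4-(TBSO)phenyl]methanone; 18 3,7-bis(tert-butyldimethylsilyloxy)-4H-chromen-4-one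
Product: 19 (2S,3R)-2-{5-[(1R,5S,6R)-6-[2-hydroxy-4-(TBSO)benzoyl]-5-[2,4-bis(TBSO)phenyl]-3-methylcyclohex-2-en-1-yl]-2-(TBSO)phenyl}-3,7-bis(TBSO)chroman-4-one
Conditions: [Rh(OH)(cod)]2 (5 mol %), MeO-F12-BIPHEP (11 mol %, antipode chosen for 2S), 18 (1.5 equiv), toluene/H2O (10:1), 50 °C
Reagents that add atoms: none
Why: Proposed new method: a Hayashi–Miyaura-type 1,4-addition in which the hydroxorhodium complex takes the aryl group from boron, the aryl–rhodium bond adds across C2=C3 of the chromone (aryl to C2, rhodium to C3/O as an oxa-π-allyl) and water releases the ketone and regenerates the hydroxo complex; the closest known reaction is the rhodium–bisphosphine-catalysed asymmetric 1,4-addition of arylboronic acids to 3-unsubstituted chromones, and the extension lies in the 3-silyloxy substituent on the acceptor. No ring is closed. C2 is set by the chiral bisphosphine, which should select the enone face independently of the remote cyclohexene stereocenters, and C3 is set under substrate control when the enol(ate) ketonises by protonation on the face opposite the pseudoaxial C2 aryl group, which places the silyloxy group cis to the aryl group. The step needs 1,4- over 1,2-selectivity (favoured by the electron-poor bisphosphine), chemoselectivity over the hindered ketone and trisubstituted alkene of 13 (neither is a competent acceptor), and preservation of the kinetic cis ketone (base-free, near-neutral medium and no free ortho-phenol on ring B to deliver a proton to the wrong face).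

Step 15
Reactants: 19 (2S,3R)-2-{5-[(1R,5S,6R)-6-[2-hydroxy-4-(TBSO)benzoyl]-5-[2,4-bis(TBSO)phenyl]-3-methylcyclohex-2-en-1-yl]-2-(TBSO)phenyl}-3,7-bis(TBSO)chroman-4-one
Product: 20 (2S,3R)-2-{5-[(1R,5S,6R)-6-(2,4-dihydroxybenzoyl)-5-(2,4-dihydroxyphenyl)-3-methylcyclohex-2-en-1-yl]-2-hydroxyphenyl}-3,7-dihydroxychroman-4-one
Conditions: HF·pyridine, pyridine, THF, 0 °C to rt
Reagents that add atoms: none
Why: Fluoride-driven cleavage of all six Si–O bonds under mildly acidic conditions, in which the phenols stay protonated so that neither the o-hydroxybenzyl ether at C2 nor the α-hydroxy ketone at C3 should epimerise; no stereocenter is touched.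

Compound list
1 | 2,4-dihydroxyacetophenone | CC(=O)c1ccc(O)cc1O | starting material
2 | 1-[2-hydroxy-4-(methoxymethoxy)phenyl]ethanone | CC(=O)c1ccc(OCOC)cc1O | intermediate
3 | 2,4-dihydroxybenzaldehyde | O=Cc1ccc(O)cc1O | starting material
4 | 2,4-bis(methoxymethoxy)benzaldehyde | O=Cc1ccc(OCOC)cc1OCOC | intermediate
5 | (E)-3-[2,4-bis(methoxymethoxy)phenyl]-1-[2-hydroxy-4-(methoxymethoxy)phenyl]prop-2-en-1-one | O=C(/C=C/c1ccc(OCOC)cc1OCOC)c1ccc(OCOC)cc1O | intermediate
6 | (E)-1,3-bis(2,4-dihydroxyphenyl)prop-2-en-1-one | O=C(/C=C/c1ccc(O)cc1O)c1ccc(O)cc1O | intermediate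
7 | (E)-3-[2,4-bis(tert-butyldimethylsilyloxy)phenyl]-1-[4-(tert-butyldimethylsilyloxy)-2-hydroxyphenyl]prop-2-en-1-one | O=C(/C=C/c1ccc(O[Si](C)(C)C(C)(C)C)cc1O[Si](C)(C)C(C)(C)C)c1ccc(O[Si](C)(C)C(C)(C)C)cc1O | intermediate
8 | 3-bromo-4-hydroxybenzaldehyde | O=Cc1ccc(O)c(Br)c1 | starting material
9 | 3-bromo-4-(tert-butyldimethylsilyloxy)benzaldehyde | O=Cc1ccc(O[Si](C)(C)C(C)(C)C)c(Br)c1 | intermediate
10 | (E)-4-[3-bromo-4-(tert-butyldimethylsilyloxy)phenyl]but-3-en-2-one | CC(=O)/C=C/c1ccc(O[Si](C)(C)C(C)(C)C)c(Br)c1 | intermediate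
11 | (E)-1-[3-bromo-4-(tert-butyldimethylsilyloxy)phenyl]-3-methylbuta-1,3-diene | CC(=C)/C=C/c1ccc(O[Si](C)(C)C(C)(C)C)c(Br)c1 | intermediate
12 | [(1R,2R,6S)-2-[3-bromo-4-(TBSO)phenyl]-6-[2,4-bis(TBSO)phenyl]-4-methylcyclohex-3-en-1-yl][2-hydroxy-4-(TBSO)phenyl]methanone | CC1=C[C@@H](c2ccc(O[Si](C)(C)C(C)(C)C)c(Br)c2)[C@H](C(=O)c2ccc(O[Si](C)(C)C(C)(C)C)cc2O)[C@@H](c2ccc(O[Si](C)(C)C(C)(C)C)cc2O[Si](C)(C)C(C)(C)C)C1 | intermediate
13 | [(1R,2R,6S)-2-[3-(5,5-dimethyl-1,3,2-dioxaborinan-2-yl)-4-(TBSO)phenyl]-6-[2,4-bis(TBSO)phenyl]-4-methylcyclohex-3-en-1-yl][2-hydroxy-4-(TBSO)phenyl]methanone | CC1=C[C@@H](c2ccc(O[Si](C)(C)C(C)(C)C)c(B3OCC(C)(C)CO3)c2)[C@H](C(=O)c2ccc(O[Si](C)(C)C(C)(C)C)cc2O)[C@@H](c2ccc(O[Si](C)(C)C(C)(C)C)cc2O[Si](C)(C)C(C)(C)C)C1 | intermediate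
14 | 7-hydroxy-4H-chromen-4-one | O=c1ccoc2cc(O)ccc12 | starting material
15 | 7-(tert-butyldimethylsilyloxy)-4H-chromen-4-one | O=c1ccoc2cc(O[Si](C)(C)C(C)(C)C)ccc12 | intermediate
16 | 2,3-epoxy-7-(tert-butyldimethylsilyloxy)chroman-4-one (racemic, cis-fused epoxide) | O=C1C2OC2Oc2cc(O[Si](C)(C)C(C)(C)C)ccc12 | intermediate
17 | 3-hydroxy-7-(tert-butyldimethylsilyloxy)-4H-chromen-4-one | O=c1c(O)coc2cc(O[Si](C)(C)C(C)(C)C)ccc12 | intermediate
18 | 3,7-bis(tert-butyldimethylsilyloxy)-4H-chromen-4-one | O=c1c(O[Si](C)(C)C(C)(C)C)coc2cc(O[Si](C)(C)C(C)(C)C)ccc12 | intermediate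
19 | (2S,3R)-2-{5-[(1R,5S,6R)-6-[2-hydroxy-4-(TBSO)benzoyl]-5-[2,4-bis(TBSO)phenyl]-3-methylcyclohex-2-en-1-yl]-2-(TBSO)phenyl}-3,7-bis(TBSO)chroman-4-one | CC1=C[C@@H](c2ccc(O[Si](C)(C)C(C)(C)C)c([C@@H]3Oc4cc(O[Si](C)(C)C(C)(C)C)ccc4C(=O)[C@@H]3O[Si](C)(C)C(C)(C)C)c2)[C@H](C(=O)c2ccc(O[Si](C)(C)C(C)(C)C)cc2O)[C@@H](c2ccc(O[Si](C)(C)C(C)(C)C)cc2O[Si](C)(C)C(C)(C)C)C1 | intermediate
20 | (2S,3R)-2-{5-[(1R,5S,6R)-6-(2,4-dihydroxybenzoyl)-5-(2,4-dihydroxyphenyl)-3-methylcyclohex-2-en-1-yl]-2-hydroxyphenyl}-3,7-dihydroxychroman-4-one | CC1=C[C@@H](c2ccc(O)c([C@@H]3Oc4cc(O)ccc4C(=O)[C@@H]3O)c2)[C@H](C(=O)c2ccc(O)cc2O)[C@@H](c2ccc(O)cc2O)C1 | target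

Total step count: 15. Longest linear sequence: 8 steps (steps 1, 3, 4, 5, 9, 10, 14, 15).

Steps most likely to fail

Step 14 (bears the label). Carbometalation of the 3-silyloxy-substituted enone by the ortho-silyloxy aryl–rhodium species may be slow, so that protodeboronation of 13 wins. Ketonisation may also occur with poor facial selectivity, or the cis ketone may epimerise at C3 to the trans series. The fallback uses known chemistry, sets out from 13 and 15 and comes back to the route at 20. The established rhodium-catalysed asymmetric 1,4-addition to a 3-unsubstituted chromone ([Rh(OH)(cod)]2, (R)-MeO-F12-BIPHEP) would join 13 and 15 to the (2R)-flavanone F1. Soft enolisation with TBSOTf/Et3N, which also silylates the chelated phenol, would give the silyl enol ether F2. Its Rubottom oxidation with dimethyldioxirane anti to the C2 aryl group, with silyl migration, would give the 2,3-trans 3-silyloxy ketone F3. A second soft enolisation (TMSOTf/Et3N) would give the enediol bis(silyl ether) F4. Kinetic protonation of F4 (MeOH, cat. pyridinium p-toluenesulfonate, low temperature) on the face opposite the aryl group would give the 2,3-cis ketone F5, which gives 20 under the conditions of step 15.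

Step 9. The exo/endo ratio or the enantioselectivity of the borate-promoted cycloaddition may be poor with the silylated partners, and the diene may polymerise under Lewis acid. The fallback sets out from 7 and 11 and comes back at 12. An uncatalysed thermal or high-pressure cycloaddition without boron would give the racemic exo adduct, that is 12 together with its enantiomer, the (1S,2S,6R) adduct F6, after chromatographic removal of the endo isomer. Preparative chromatography on a chiral stationary phase would then provide 12.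

Step 15. Slow cleavage of the hindered C3 silyl ether may force long exposure, during which the free 2′-hydroxyl can assist ring opening at C2 or the α-hydroxy ketone can enolise, with drift to the 2,3-trans isomer. The fallback changes the protecting-group design, sets out from 17 and comes back at 20. Silylation of 17 with TESCl/imidazole would give the 3-triethylsilyloxy chromone F7. The addition of step 14 with 13 would give the 3-O-triethylsilyl adduct F8. The labile secondary silyl ether and the aryl silyl ethers of F8 would then be removed in a brief treatment with Et3N·3HF in MeCN to give 20.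

Further compounds
F1 | step 14 | (2R)-2-{5-[(1R,5S,6R)-6-[2-hydroxy-4-(TBSO)benzoyl]-5-[2,4-bis(TBSO)phenyl]-3-methylcyclohex-2-en-1-yl]-2-(TBSO)phenyl}-7-(TBSO)chroman-4-one | CC1=C[C@@H](c2ccc(O[Si](C)(C)C(C)(C)C)c([C@@H]3Oc4cc(O[Si](C)(C)C(C)(C)C)ccc4C(=O)C3)c2)[C@H](C(=O)c2ccc(O[Si](C)(C)C(C)(C)C)cc2O)[C@@H](c2ccc(O[Si](C)(C)C(C)(C)C)cc2O[Si](C)(C)C(C)(C)C)C1
F2 | step 14 | (2R)-4,7-bis(TBSO)-2H-chromene silyl enol ether of F1 with the benzoyl 2-hydroxyl silylated | CC1=C[C@@H](c2ccc(O[Si](C)(C)C(C)(C)C)c([C@@H]3Oc4cc(O[Si](C)(C)C(C)(C)C)ccc4C(O[Si](C)(C)C(C)(C)C)=C3)c2)[C@H](C(=O)c2ccc(O[Si](C)(C)C(C)(C)C)cc2O[Si](C)(C)C(C)(C)C)[C@@H](c2ccc(O[Si](C)(C)C(C)(C)C)cc2O[Si](C)(C)C(C)(C)C)C1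
F3 | step 14 | (2S,3S)-2,3-trans 3,7-bis(TBSO)chroman-4-one with all seven hydroxyls silylated | CC1=C[C@@H](c2ccc(O[Si](C)(C)C(C)(C)C)c([C@@H]3Oc4cc(O[Si](C)(C)C(C)(C)C)ccc4C(=O)[C@H]3O[Si](C)(C)C(C)(C)C)c2)[C@H](C(=O)c2ccc(O[Si](C)(C)C(C)(C)C)cc2O[Si](C)(C)C(C)(C)C)[C@@H](c2ccc(O[Si](C)(C)C(C)(C)C)cc2O[Si](C)(C)C(C)(C)C)C1
F4 | step 14 | (2S)-3-(TBSO)-4-(trimethylsilyloxy)-2H-chromene enediol bis(silyl ether) derived from F3 | CC1=C[C@@H](c2ccc(O[Si](C)(C)C(C)(C)C)c([C@@H]3Oc4cc(O[Si](C)(C)C(C)(C)C)ccc4C(O[Si](C)(C)C)=C3O[Si](C)(C)C(C)(C)C)c2)[C@H](C(=O)c2ccc(O[Si](C)(C)C(C)(C)C)cc2O[Si](C)(C)C(C)(C)C)[C@@H](c2ccc(O[Si](C)(C)C(C)(C)C)cc2O[Si](C)(C)C(C)(C)C)C1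
F5 | step 14 | (2S,3R)-2,3-cis 3,7-bis(TBSO)chroman-4-one with all seven hydroxyls silylated | CC1=C[C@@H](c2ccc(O[Si](C)(C)C(C)(C)C)c([C@@H]3Oc4cc(O[Si](C)(C)C(C)(C)C)ccc4C(=O)[C@@H]3O[Si](C)(C)C(C)(C)C)c2)[C@H](C(=O)c2ccc(O[Si](C)(C)C(C)(C)C)cc2O[Si](C)(C)C(C)(C)C)[C@@H](c2ccc(O[Si](C)(C)C(C)(C)C)cc2O[Si](C)(C)C(C)(C)C)C1
F6 | step 9 | [(1S,2S,6R)-2-[3-bromo-4-(TBSO)phenyl]-6-[2,4-bis(TBSO)phenyl]-4-methylcyclohex-3-en-1-yl][2-hydroxy-4-(TBSO)phenyl]methanone (enantiomer of 12) | CC1=C[C@H](c2ccc(O[Si](C)(C)C(C)(C)C)c(Br)c2)[C@@H](C(=O)c2ccc(O[Si](C)(C)C(C)(C)C)cc2O)[C@H](c2ccc(O[Si](C)(C)C(C)(C)C)cc2O[Si](C)(C)C(C)(C)C)C1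
F7 | step 15 | 7-(tert-butyldimethylsilyloxy)-3-(triethylsilyloxy)-4H-chromen-4-one | O=c1c(O[Si](CC)(CC)CC)coc2cc(O[Si](C)(C)C(C)(C)C)ccc12
F8 | step 15 | (2S,3R)-3-O-triethylsilyl analogue of 19 | CC1=C[C@@H](c2ccc(O[Si](C)(C)C(C)(C)C)c([C@@H]3Oc4cc(O[Si](C)(C)C(C)(C)C)ccc4C(=O)[C@@H]3O[Si](CC)(CC)CC)c2)[C@H](C(=O)c2ccc(O[Si](C)(C)C(C)(C)C)cc2O)[C@@H](c2ccc(O[Si](C)(C)C(C)(C)C)cc2O[Si](C)(C)C(C)(C)C)C1
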